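**Retrosynthetic overview** (side chain numbered from the arene)
1. Target 16 ⇐ dipivalate 15 ⇐ terminal alkyne 10 + benzylic bromide 13: the C1–C2 bond is made by Zr-catalysed methylalumination / Pd benzylation, which also fixes the 2E olefin.
2. 10 ⇐ enal 8 + allenylboronate 9: the C4–C5 bond and the only stereocentre (5S) come from catalytic asymmetric propargylboration.
3. 8 ⇐ 12-oxofarnesyl acetate 3: key step, the furan is closed by a new C–O bond between the aldehyde oxygen and the γ-carbon of the terminal α-methyl enal; the 6E and 10E olefins are carried over from farnesol.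
4. 3 ⇐ E,E-farnesyl acetate 1 (terminal allylic oxidation); 13 ⇐ 2,6-dimethylhydroquinone 11 (acylation, benzylic bromination).
5. Rings: the benzene ring is bought; the furan is the only ring made (step 2), before the chain is joined to the arene.

Assumption: the SMILES is read as 5S at the carbinol with all three chain olefins E, and pure E,E-farnesyl acetate is taken as bought (otherwise one acetylation of E,E-farnesol precedes step 1).

**Step 1**
Reactants: 1 (2E,6E)-3,7,11-trimethyldodeca-2,6,10-trien-1-yl acetate (E,E-farnesyl acetate)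
Product: 3 (2E,6E,10E)-3,7,11-trimethyl-12-oxododeca-2,6,10-trien-1-yl acetate, via 12-hydroxyfarnesyl acetate 2 (not isolated)
Conditions: SeO2 (0.3 equiv), t-BuOOH (70% aq., 3 equiv), salicylic acid (0.1 equiv), CH2Cl2, 0 °C to rt; aqueous work-up; then MnO2 (15 equiv), CH2Cl2, rt
Reagents that add atoms: tert-butyl hydroperoxide, CC(C)(C)OO (source of the new oxygen, passed on through SeO2, O=[Se]=O)
Why: Sharpless SeO2/t-BuOOH allylic oxidation attacks the E-methyl of the terminal trisubstituted olefin (the 2,3-olefin is deactivated by the allylic acetate), and MnO2 then converges the crude alcohol/aldehyde mixture on enal 3.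

**Step 2**
Reactants: 3 (2E,6E,10E)-3,7,11-trimethyl-12-oxododeca-2,6,10-trien-1-yl acetate
Product: 6 (2E,6E)-3,7-dimethyl-8-(4-methylfuran-2-yl)octa-2,6-dien-1-yl acetate, via pyrrolidine dienamine 4 (not isolated), via Z-γ-iodo enal 5 (not isolated)
Conditions: pyrrolidine (1.05 equiv), 4 Å MS, CH2Cl2, 0 °C to rt; N-iodosuccinimide (1.05 equiv), −78 °C, dark; then NaOAc/AcOH buffer (pH 5), NaI (0.1 equiv), THF–H2O, rt to 40 °C
Reagents that add atoms: none
Why: Proposed new method: one-flask dehydrogenative cycloisomerisation of an α-methyl enal to a 3-methylfuran in which the aldehyde oxygen becomes the ring oxygen – pyrrolidine turns 3 into Stork dienamine 4, by far the most nucleophilic π-system present, which N-iodosuccinimide iodinates at the γ-carbon (or at the α-carbon, followed by allylic 1,3-shift of iodide); buffered hydrolysis (amine held as its ammonium salt, so it cannot be N-allylated) gives allylic iodide 5, whose E and Z forms interconvert by iodide SN2′ exchange, and in the Z form the carbonyl oxygen displaces iodide (5-exo-tet) to a 2H-furanium ion that loses the former γ-proton and aromatises irreversibly; the closest known reactions are enamine-mediated α-iodination of aldehydes, γ-functionalisation of dienamines from α-branched enals, and ring closure of γ-halo or γ-hydroxy enals and enones to furans.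

**Step 3**
Reactants: 6 (2E,6E)-3,7-dimethyl-8-(4-methylfuran-2-yl)octa-2,6-dien-1-yl acetate
Product: 7 (2E,6E)-3,7-dimethyl-8-(4-methylfuran-2-yl)octa-2,6-dien-1-ol
Conditions: K2CO3 (0.2 equiv), MeOH, 0 °C to rt
Reagents that add atoms: none
Why: Base-catalysed transesterification (methanolysis) of the allylic acetate leaves the furan and both olefins untouched.

**Step 4**
Reactants: 7 (2E,6E)-3,7-dimethyl-8-(4-methylfuran-2-yl)octa-2,6-dien-1-ol
Product: 8 (2E,6E)-3,7-dimethyl-8-(4-methylfuran-2-yl)octa-2,6-dienal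
Conditions: MnO2 (15 equiv), CH2Cl2, rt
Reagents that add atoms: none
Why: MnO2 allylic oxidation is selective for the primary allylic alcohol and keeps the E geometry of the enal.

**Step 5**
Reactants: 8 (2E,6E)-3,7-dimethyl-8-(4-methylfuran-2-yl)octa-2,6-dienal; 9 4,4,5,5-tetramethyl-2-(propa-1,2-dien-1-yl)-1,3,2-dioxaborolane (allenylboronic acid pinacol ester)
Product: 10 (4S,5E,9E)-6,10-dimethyl-11-(4-methylfuran-2-yl)undeca-5,9-dien-1-yn-4-ol
Conditions: (S)-TRIP phosphoric acid [(S)-3,3′-bis(2,4,6-triisopropylphenyl)-1,1′-binaphthyl-2,2′-diyl hydrogen phosphate] (10 mol %), 9 (1.5 equiv), 4 Å MS, toluene, −20 °C; aq. NaHCO3 work-up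
Reagents that add atoms: none
Why: Chiral phosphoric acid-catalysed propargylboration through a closed six-membered transition state (SE2′ transfer of the allenyl unit gives the terminal alkyne); (S)-TRIP, the antipode of the catalyst that gives R carbinols by Re-face attack, directs 9 to the Si face of enal 8 and so sets the S carbinol.

**Step 6**
Reactants: 11 2,6-dimethylbenzene-1,4-diol (2,6-dimethylhydroquinone)
Product: 12 2,6-dimethyl-1,4-phenylene bis(2,2-dimethylpropanoate)
Conditions: t-BuCOCl (3 equiv), Et3N (4 equiv), DMAP (0.2 equiv), CH2Cl2, reflux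
Reagents that add atoms: pivaloyl chloride, CC(C)(C)C(=O)Cl
Why: DMAP-catalysed acylation of both phenols; the pivalates deactivate the ring towards electrophilic bromination and are hindered enough to resist organoaluminium reagents.

**Step 7**
Reactants: 12 2,6-dimethyl-1,4-phenylene bis(2,2-dimethylpropanoate)
Product: 13 2-(bromomethyl)-6-methyl-1,4-phenylene bis(2,2-dimethylpropanoate)
Conditions: N-bromosuccinimide (0.95 equiv), AIBN (5 mol %), PhCF3, 80 °C
Reagents that add atoms: N-bromosuccinimide, O=C1CCC(=O)N1Br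
Why: Wohl–Ziegler benzylic bromination; the two methyl groups are equivalent, so monobromination gives one constitutional isomer and sub-stoichiometric NBS limits the dibromide.

**Step 8**
Reactants: 10 (4S,5E,9E)-6,10-dimethyl-11-(4-methylfuran-2-yl)undeca-5,9-dien-1-yn-4-ol; 13 2-(bromomethyl)-6-methyl-1,4-phenylene bis(2,2-dimethylpropanoate)
Product: 15 2-[(2E,5S,6E,10E)-5-hydroxy-3,7,11-trimethyl-12-(4-methylfuran-2-yl)dodeca-2,6,10-trien-1-yl]-6-methyl-1,4-phenylene bis(2,2-dimethylpropanoate), via alkenylalane 14 (not isolated)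
Conditions: Me3Al (3.5 equiv), Cp2ZrCl2 (0.25 equiv), CH2Cl2, −20 °C to rt; volatiles removed; then 13 (1.1 equiv), Pd(PPh3)4 (5 mol %), THF, rt; aq. potassium sodium tartrate work-up
Reagents that add atoms: trimethylaluminium, C[Al](C)C
Why: Negishi zirconium-catalysed methylalumination adds Me–Al syn across the terminal alkyne with methyl at the internal carbon (carbinol masked in situ as its aluminium alkoxide), which fixes the 2E olefin, and alkenylalane 14 then undergoes Negishi-type Pd-catalysed cross-coupling with benzylic bromide 13 with retention of geometry.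

**Step 9**
Reactants: 15 2-[(2E,5S,6E,10E)-5-hydroxy-3,7,11-trimethyl-12-(4-methylfuran-2-yl)dodeca-2,6,10-trien-1-yl]-6-methyl-1,4-phenylene bis(2,2-dimethylpropanoate)
Product: 16 2-[(2E,5S,6E,10E)-5-hydroxy-3,7,11-trimethyl-12-(4-methylfuran-2-yl)dodeca-2,6,10-trien-1-yl]-6-methylbenzene-1,4-diol
Conditions: LiAlH4 (3 equiv), THF, 0 °C, argon; degassed aq. potassium sodium tartrate/Na2S2O4 work-up
Reagents that add atoms: none
Why: Hydride reduction of the two aryl esters (including the hindered one) is non-acidic, so the furan, the allylic alcohol and its stereocentre survive, and the dithionite work-up under argon keeps the hydroquinone from oxidising to the quinone.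

**Compound list**
1 | (2E,6E)-3,7,11-trimethyldodeca-2,6,10-trien-1-yl acetate | CC(=O)OC/C=C(\C)CC/C=C(\C)CCC=C(C)C | starting material
2 | (2E,6E,10E)-12-hydroxy-3,7,11-trimethyldodeca-2,6,10-trien-1-yl acetate | CC(=O)OC/C=C(\C)CC/C=C(\C)CC/C=C(\C)CO | intermediate (not isolated)
3 | (2E,6E,10E)-3,7,11-trimethyl-12-oxododeca-2,6,10-trien-1-yl acetate | CC(=O)OC/C=C(\C)CC/C=C(\C)CC/C=C(\C)C=O | intermediate
4 | (2E,6E,9E,11E)-3,7,11-trimethyl-12-(pyrrolidin-1-yl)dodeca-2,6,9,11-tetraen-1-yl acetate | CC(=O)OC/C=C(\C)CC/C=C(\C)C/C=C/C(C)=C/N1CCCC1 | intermediate (not isolated)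
5 | (2E,6E,10Z)-9-iodo-3,7,11-trimethyl-12-oxododeca-2,6,10-trien-1-yl acetate (racemic at C9) | CC(=O)OC/C=C(\C)CC/C=C(\C)CC(I)/C=C(/C)C=O | intermediate (not isolated)
6 | (2E,6E)-3,7-dimethyl-8-(4-methylfuran-2-yl)octa-2,6-dien-1-yl acetate | CC(=O)OC/C=C(\C)CC/C=C(\C)Cc1cc(C)co1 | intermediate
7 | (2E,6E)-3,7-dimethyl-8-(4-methylfuran-2-yl)octa-2,6-dien-1-ol | OC/C=C(\C)CC/C=C(\C)Cc1cc(C)co1 | intermediate
8 | (2E,6E)-3,7-dimethyl-8-(4-methylfuran-2-yl)octa-2,6-dienal | O=C/C=C(\C)CC/C=C(\C)Cc1cc(C)co1 | intermediate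
9 | 4,4,5,5-tetramethyl-2-(propa-1,2-dien-1-yl)-1,3,2-dioxaborolane | C=C=CB1OC(C)(C)C(C)(C)O1 | starting material
10 | (4S,5E,9E)-6,10-dimethyl-11-(4-methylfuran-2-yl)undeca-5,9-dien-1-yn-4-ol | C/C(=C\[C@@H](O)CC#C)CC/C=C(\C)Cc1cc(C)co1 | intermediate
11 | 2,6-dimethylbenzene-1,4-diol | Cc1cc(O)cc(C)c1O | starting material
12 | 2,6-dimethyl-1,4-phenylene bis(2,2-dimethylpropanoate) | Cc1cc(OC(=O)C(C)(C)C)cc(C)c1OC(=O)C(C)(C)C | intermediate
13 | 2-(bromomethyl)-6-methyl-1,4-phenylene bis(2,2-dimethylpropanoate) | BrCc1cc(OC(=O)C(C)(C)C)cc(C)c1OC(=O)C(C)(C)C | intermediate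
14 | dimethyl[(1E,4S,5E,9E)-4-(dimethylalumanyloxy)-2,6,10-trimethyl-11-(4-methylfuran-2-yl)undeca-1,5,9-trien-1-yl]alumane | C/C(=C\[C@@H](O[Al](C)C)C/C(C)=C/[Al](C)C)CC/C=C(\C)Cc1cc(C)co1 | intermediate (not isolated)
15 | 2-[(2E,5S,6E,10E)-5-hydroxy-3,7,11-trimethyl-12-(4-methylfuran-2-yl)dodeca-2,6,10-trien-1-yl]-6-methyl-1,4-phenylene bis(2,2-dimethylpropanoate) | C/C(=C\[C@@H](O)C/C(C)=C/Cc1cc(OC(=O)C(C)(C)C)cc(C)c1OC(=O)C(C)(C)C)CC/C=C(\C)Cc1cc(C)co1 | intermediate
16 | 2-[(2E,5S,6E,10E)-5-hydroxy-3,7,11-trimethyl-12-(4-methylfuran-2-yl)dodeca-2,6,10-trien-1-yl]-6-methylbenzene-1,4-diol | C/C(=C\[C@@H](O)C/C(C)=C/Cc1cc(O)cc(C)c1O)CC/C=C(\C)Cc1cc(C)co1 | target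

**Totals**
Total step count: 9. Longest linear sequence: 7 (steps 1, 2, 3, 4, 5, 8, 9 from 1); steps 6 and 7 form the two-step arene branch.

**Three steps most likely to fail**

Step 2 (the proposed new furan closure). The allylic iodide 5 may lose HI to a conjugated dienal instead of closing, or the E isomer may not equilibrate fast enough. The fallback uses known chemistry, sets out from enal 3 and comes back at furan 6. Enal 3 is silylated (TBSOTf, Et3N, CH2Cl2, −78 °C) to the tert-butyldimethylsilyl dienol ether F1. F1 is oxidised at its electron-rich γ,δ-double bond with dimethyldioxirane at −78 °C (vinylogous Rubottom oxidation, silicon removed on mildly acidic aqueous work-up) to the γ-hydroxy enal F2. F2 is then cyclodehydrated to 6 with pyridinium p-toluenesulfonate in warm toluene, with a few mol % pyrrolidine for iminium-mediated E/Z equilibration.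

Step 5 (asymmetric propargylboration). The β,β-disubstituted enal may react slowly or with eroded ee, and the acid catalyst may attack the furan on long reaction times. The fallback sets out from alcohol 7 and comes back at alkyne 10, bypassing enal 8. Alcohol 7 undergoes iridium-catalysed transfer-hydrogenative propargylation with 3-chloro-1-(trimethylsilyl)prop-1-yne ([Ir(cod)Cl]2, the SEGPHOS enantiomer that gives the S carbinol, 3-nitrobenzoic acid, K3PO4, THF, 60 °C) to give the silyl alkyne F3. K2CO3 in MeOH then removes the silyl group to give 10.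

Step 8 (methylalumination / benzylation). The Lewis-acidic medium may ionise the allylic aluminium alkoxide (racemisation or elimination), residual Me3Al may attack the pivalates, or methyl instead of alkenyl may transfer. The fallback sets out from 10 and 13 and comes back at 15 with reversed coupling polarity, so the esters never meet organoaluminium. The alkenylalane from 10 is quenched with I2 at −30 °C to give the E-vinyl iodide F4. Bromide 13 is converted with zinc dust and LiCl in THF into the benzylzinc bromide F5. Negishi coupling of F4 with F5 (2.2 equiv, slow addition so the free hydroxyl is tolerated, Pd(PPh3)4, THF, rt) gives 15.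

Further compounds
F1 | step 2 | (2E,6E,9E,11E)-12-[(tert-butyldimethylsilyl)oxy]-3,7,11-trimethyldodeca-2,6,9,11-tetraen-1-yl acetate | CC(=O)OC/C=C(\C)CC/C=C(\C)C/C=C/C(C)=C/O[Si](C)(C)C(C)(C)C
F2 | step 2 | (2E,6E,10E)-9-hydroxy-3,7,11-trimethyl-12-oxododeca-2,6,10-trien-1-yl acetate | CC(=O)OC/C=C(\C)CC/C=C(\C)CC(O)/C=C(\C)C=O
F3 | step 5 | (4S,5E,9E)-6,10-dimethyl-11-(4-methylfuran-2-yl)-1-(trimethylsilyl)undeca-5,9-dien-1-yn-4-ol | C/C(=C\[C@@H](O)CC#C[Si](C)(C)C)CC/C=C(\C)Cc1cc(C)co1
F4 | step 8 | (1E,4S,5E,9E)-1-iodo-2,6,10-trimethyl-11-(4-methylfuran-2-yl)undeca-1,5,9-trien-4-ol | C/C(=C\[C@@H](O)C/C(C)=C/I)CC/C=C(\C)Cc1cc(C)co1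
F5 | step 8 | [2,5-bis(2,2-dimethylpropanoyloxy)-3-methylbenzyl]zinc bromide | Br[Zn]Cc1cc(OC(=O)C(C)(C)C)cc(C)c1OC(=O)C(C)(C)C
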